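Assumption: the target SMILES has no stereocentre and no stereogenic double bond. It is therefore achiral and needs no enantioselective step. The racemic centres that arise along the way are all erased again.

**Retrosynthetic overview**
1. The target comes from its tetraacetate, which comes from an aromatic Claisen [3,3] shift of the 7-O-prenyl ether. This shift makes the C8–CMe2CH=CH2 bond and is placed late, so the alkene never meets oxidant or H2.
2. The 7-O-prenyl ether comes from 2'-hydroxygenistein by peracetylation, selective 7-O-deacetylation and Mitsunobu etherification with prenol.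
3. 2'-Hydroxygenistein comes from the tetrabenzyl isoflavone. That arises by ring C closure of a 2-aryl-3,3-dimethoxypropanone, itself made by oxidative 1,2-aryl shift of a chalcone.
4. The chalcone comes from the key intermolecular Claisen–Schmidt aldol condensation of the ring A acetophenone and the ring B benzaldehyde. The new bond ends up as C2–C3 of the isoflavone.
5. Rings A and B are bought (phloroacetophenone and 2,4-dihydroxybenzaldehyde). Only ring C, the pyranone, is built.

**Step 1**
Reactants: 1 2,4,6-trihydroxyacetophenone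
Product: 2 1-[2,4-bis(benzyloxy)-6-hydroxyphenyl]ethan-1-one
Conditions: BnBr (2.1 equiv), K2CO3 (2.5 equiv), DMF, 60 °C
Reagents that add atoms: benzyl bromide, BrCc1ccccc1
Why: In this Williamson ether synthesis the 4-OH and one ortho OH are alkylated, while the last ortho OH stays hydrogen-bonded to the acetyl C=O and does not react with the limited BnBr; no stereocentre forms.

**Step 2**
Reactants: 3 2,4-dihydroxybenzaldehyde
Product: 4 2,4-bis(benzyloxy)benzaldehyde
Conditions: BnBr (2.3 equiv), K2CO3 (3 equiv), DMF, 60 °C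
Reagents that add atoms: benzyl bromide, BrCc1ccccc1
Why: Exhaustive Williamson ether synthesis gives acid- and base-stable ethers that keep ring B electron-rich for the later aryl shift; no stereocentre forms.

**Step 3 (key step)**
Reactants: 2 1-[2,4-bis(benzyloxy)-6-hydroxyphenyl]ethan-1-one; 4 2,4-bis(benzyloxy)benzaldehyde
Product: 6 (E)-1-[2,4-bis(benzyloxy)-6-hydroxyphenyl]-3-[2,4-bis(benzyloxy)phenyl]prop-2-en-1-one, via aldol adduct 5 (not isolated)
Conditions: KOH (50% aq, 12 equiv), EtOH/THF, rt, 48 h; then 1 M HCl, 0 °C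
Reagents that add atoms: none
Why: In this Claisen–Schmidt crossed aldol condensation only 2 can enolise and only 4 is a good acceptor, and E1cB loss of water from the racemic aldol erases its carbinol centre and gives the E-enone under thermodynamic control.

**Step 4**
Reactants: 6 the (E)-2'-hydroxychalcone
Product: 7 3,5-bis(benzyloxy)-2-[(E)-3-[2,4-bis(benzyloxy)phenyl]prop-2-enoyl]phenyl acetate
Conditions: Ac2O, pyridine, DMAP (cat.), CH2Cl2, 0 °C to rt
Reagents that add atoms: acetic anhydride, CC(=O)OC(C)=O
Why: DMAP-catalysed O-acylation masks the free phenol, so it is neither oxidised by trivalent thallium nor able to close to a flavanone or aurone; the E-alkene is untouched.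

**Step 5**
Reactants: 7 the 2'-acetoxychalcone
Product: 8 racemic 3,5-bis(benzyloxy)-2-{2-[2,4-bis(benzyloxy)phenyl]-3,3-dimethoxypropanoyl}phenyl acetate
Conditions: Tl(NO3)3·3H2O (1.15 equiv), MeOH/CH2Cl2 3:1, rt, 4 h
Reagents that add atoms: methanol, CO
Why: In this oxidative 1,2-aryl migration, methoxythallation of the enone is followed by shift of the very electron-rich 2,4-dibenzyloxyphenyl group from C-beta to C-alpha as monovalent thallium leaves, and the new alpha centre is racemic and is erased in step 6.

**Step 6**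
Reactants: 8 the acetoxy acetal
Product: 10 5,7-bis(benzyloxy)-3-[2,4-bis(benzyloxy)phenyl]-4H-chromen-4-one, via phenol acetal 9 (not isolated)
Conditions: conc. HCl (10% v/v), MeOH/THF, reflux, 3 h
Reagents that add atoms: none
Why: Acid-catalysed transesterification frees the ring A phenol, which cyclocondenses onto the acetal carbon with loss of two methanol molecules to give ring C, while the retained ring B 2-O-benzyl group rules out competing benzofuran closure.

**Step 7**
Reactants: 10 the tetra-O-benzyl isoflavone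
Product: 11 5,7-dihydroxy-3-(2,4-dihydroxyphenyl)-4H-chromen-4-one (2'-hydroxygenistein)
Conditions: H2 (1 atm), 10% Pd/C, THF/MeOH, rt, stopped after uptake of 4 equiv
Reagents that add atoms: none
Why: Catalytic hydrogenolysis of aryl benzyl ethers is faster than reduction of the conjugated C2=C3 bond, and it is done before any isolated alkene is present.

**Step 8**
Reactants: 11 2'-hydroxygenistein
Product: 12 5,7,2',4'-tetraacetoxyisoflavone
Conditions: Ac2O (excess), pyridine, DMAP (cat.), rt, 16 h
Reagents that add atoms: acetic anhydride, CC(=O)OC(C)=O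
Why: Exhaustive O-acetylation, including the chelated 5-OH thanks to DMAP, installs groups that can be removed at the end without acid, oxidant or H2.

**Step 9**
Reactants: 12 the tetraacetate
Product: 13 5,2',4'-triacetoxy-7-hydroxyisoflavone
Conditions: PhSH (1.3 equiv), imidazole (0.4 equiv), NMP, 0 °C to rt
Reagents that add atoms: none
Why: In this chemoselective thiolysis (acyl transfer) the 7-acetate reacts first because it is the ester of the most acidic phenol, a vinylogous acid conjugated with C4=O, whereas the 5-acetate is hindered and the ring B acetates are ordinary aryl esters.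

**Step 10**
Reactants: 13 5,2',4'-triacetoxy-7-hydroxyisoflavone; 14 3-methylbut-2-en-1-ol (prenol)
Product: 15 5,2',4'-triacetoxy-7-(3-methylbut-2-enyloxy)isoflavone
Conditions: PPh3 (1.5 equiv), DIAD (1.5 equiv), THF, 0 °C to rt
Reagents that add atoms: none
Why: Mitsunobu etherification of an acidic phenol with a primary allylic alcohol proceeds by SN2 without allylic transposition and, being neutral, leaves the acetates in place.

**Step 11**
Reactants: 15 the 7-O-prenyl ether
Product: 18 5,7,2',4'-tetraacetoxy-8-(2-methylbut-3-en-2-yl)isoflavone, via ortho-dienone 16 (not isolated), via free phenol 17 (not isolated)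
Conditions: Ac2O (5 equiv), PhNEt2, sealed tube, 190 °C, Ar, 4 h
Reagents that add atoms: acetic anhydride, CC(=O)OC(C)=O
Why: The aromatic Claisen [3,3] rearrangement inverts the prenyl unit and goes to C8 (higher C7–C8 bond order in the benzopyranone; C6 shielded by the 5-acetate), the quaternary para carbon C4a blocks a follow-up Cope shift, the transient racemic C8 centre is lost on tautomerisation, and Ac2O traps the phenol before abnormal Claisen or dihydrofuran closure.

**Step 12**
Reactants: 18 the tetraacetate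
Product: 19 5,7-dihydroxy-3-(2,4-dihydroxyphenyl)-8-(2-methylbut-3-en-2-yl)-4H-chromen-4-one (target)
Conditions: K2CO3 (6 equiv), MeOH/THF, 0 °C to rt, Ar, 2 h; then 1 M HCl to pH 4
Reagents that add atoms: none
Why: Base-mediated transesterification (methanolysis) removes all four aryl acetates without touching the alkene, and the 7-phenoxide formed first deactivates the pyranone towards nucleophilic ring opening; no stereocentre is involved.

**Compound list**
1 | 2,4,6-trihydroxyacetophenone | CC(=O)c1c(O)cc(O)cc1O | starting material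
2 | 1-[2,4-bis(benzyloxy)-6-hydroxyphenyl]ethan-1-one | CC(=O)c1c(O)cc(OCc2ccccc2)cc1OCc1ccccc1 | intermediate
3 | 2,4-dihydroxybenzaldehyde | O=Cc1ccc(O)cc1O | starting material
4 | 2,4-bis(benzyloxy)benzaldehyde | O=Cc1ccc(OCc2ccccc2)cc1OCc1ccccc1 | intermediate
5 | racemic 1-[2,4-bis(benzyloxy)-6-hydroxyphenyl]-3-[2,4-bis(benzyloxy)phenyl]-3-hydroxypropan-1-one (not isolated) | O=C(CC(O)c1ccc(OCc2ccccc2)cc1OCc1ccccc1)c1c(O)cc(OCc2ccccc2)cc1OCc1ccccc1 | intermediate
6 | (E)-1-[2,4-bis(benzyloxy)-6-hydroxyphenyl]-3-[2,4-bis(benzyloxy)phenyl]prop-2-en-1-one | O=C(/C=C/c1ccc(OCc2ccccc2)cc1OCc1ccccc1)c1c(O)cc(OCc2ccccc2)cc1OCc1ccccc1 | intermediate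
7 | 3,5-bis(benzyloxy)-2-[(E)-3-[2,4-bis(benzyloxy)phenyl]prop-2-enoyl]phenyl acetate | CC(=O)Oc1cc(OCc2ccccc2)cc(OCc2ccccc2)c1C(=O)/C=C/c1ccc(OCc2ccccc2)cc1OCc1ccccc1 | intermediate
8 | racemic 3,5-bis(benzyloxy)-2-{2-[2,4-bis(benzyloxy)phenyl]-3,3-dimethoxypropanoyl}phenyl acetate | COC(OC)C(C(=O)c1c(OC(C)=O)cc(OCc2ccccc2)cc1OCc1ccccc1)c1ccc(OCc2ccccc2)cc1OCc1ccccc1 | intermediate
9 | racemic 1-[2,4-bis(benzyloxy)-6-hydroxyphenyl]-2-[2,4-bis(benzyloxy)phenyl]-3,3-dimethoxypropan-1-one (not isolated) | COC(OC)C(C(=O)c1c(O)cc(OCc2ccccc2)cc1OCc1ccccc1)c1ccc(OCc2ccccc2)cc1OCc1ccccc1 | intermediate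
10 | 5,7-bis(benzyloxy)-3-[2,4-bis(benzyloxy)phenyl]-4H-chromen-4-one | O=c1c(-c2ccc(OCc3ccccc3)cc2OCc2ccccc2)coc2cc(OCc3ccccc3)cc(OCc3ccccc3)c12 | intermediate
11 | 5,7-dihydroxy-3-(2,4-dihydroxyphenyl)-4H-chromen-4-one | O=c1c(-c2ccc(O)cc2O)coc2cc(O)cc(O)c12 | intermediate
12 | 5,7,2',4'-tetraacetoxyisoflavone | CC(=O)Oc1ccc(-c2coc3cc(OC(C)=O)cc(OC(C)=O)c3c2=O)c(OC(C)=O)c1 | intermediate
13 | 5,2',4'-triacetoxy-7-hydroxyisoflavone | CC(=O)Oc1ccc(-c2coc3cc(O)cc(OC(C)=O)c3c2=O)c(OC(C)=O)c1 | intermediate
14 | 3-methylbut-2-en-1-ol | CC(C)=CCO | starting material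
15 | 5,2',4'-triacetoxy-7-(3-methylbut-2-enyloxy)isoflavone | CC(C)=CCOc1cc(OC(C)=O)c2c(=O)c(-c3ccc(OC(C)=O)cc3OC(C)=O)coc2c1 | intermediate
16 | racemic 5-acetoxy-3-(2,4-diacetoxyphenyl)-8-(2-methylbut-3-en-2-yl)-8H-chromene-4,7-dione (not isolated) | C=CC(C)(C)C1C(=O)C=C(OC(C)=O)C2=C1OC=C(c1ccc(OC(C)=O)cc1OC(C)=O)C2=O | intermediate
17 | 5,2',4'-triacetoxy-7-hydroxy-8-(2-methylbut-3-en-2-yl)isoflavone (not isolated) | C=CC(C)(C)c1c(O)cc(OC(C)=O)c2c(=O)c(-c3ccc(OC(C)=O)cc3OC(C)=O)coc12 | intermediate
18 | 5,7,2',4'-tetraacetoxy-8-(2-methylbut-3-en-2-yl)isoflavone | C=CC(C)(C)c1c(OC(C)=O)cc(OC(C)=O)c2c(=O)c(-c3ccc(OC(C)=O)cc3OC(C)=O)coc12 | intermediate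
19 | 5,7-dihydroxy-3-(2,4-dihydroxyphenyl)-8-(2-methylbut-3-en-2-yl)-4H-chromen-4-one | C=CC(C)(C)c1c(O)cc(O)c2c(=O)c(-c3ccc(O)cc3O)coc12 | target

**Total step count:** 12.
**Longest linear sequence:** 11 (steps 1 and 3 to 12; step 2 is a one-step side branch).

**Three steps most likely to fail**

**Step 11 (Claisen rearrangement).** The risks are partial attack at C6 and thermal loss of isoprene. Material that loses the prenyl group reappears as 12 and can be recycled.

The fallback replaces the sigmatropic shift by a cross-coupling. It sets out from 13 and comes back at 18.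
- 13 is iodinated with NIS in DMF at 0 °C, ortho to the free 7-OH at the less hindered C8. This gives 5,2',4'-triacetoxy-7-hydroxy-8-iodoisoflavone F1.
- F1 is acetylated (Ac2O, pyridine) to 5,7,2',4'-tetraacetoxy-8-iodoisoflavone F2.
- F2 is coupled with prenylboronic acid pinacol ester in a gamma-selective Suzuki–Miyaura allylation. The conditions are Pd(OAc)2, a bulky dialkylbiarylphosphine chosen for branched selectivity, K3PO4 and THF/H2O at 40 to 60 °C. Bond formation at the CMe2 terminus gives the 1,1-dimethylallyl group.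
- The crude product is re-acetylated (Ac2O, pyridine) to converge on 18.

**Step 9 (selective 7-O-deacetylation).** The risk is that the 4'-acetate is also lost.

The fallback uses selective alkylation instead of selective deprotection. It sets out from 11 and comes back at 15.
- 11 is treated with exactly 1.0 equiv KOtBu in DMF at 0 °C. This forms only the 7-phenoxide, because the 7-OH is the most acidic.
- Prenyl bromide (1.0 equiv) then alkylates it to 5-hydroxy-3-(2,4-dihydroxyphenyl)-7-(3-methylbut-2-enyloxy)-4H-chromen-4-one F3.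
- Acetylation of the three remaining OH groups (Ac2O, pyridine, DMAP) gives 15.

**Step 5 (thallium-mediated aryl shift).** The risks are ring thallation or over-oxidation of the electron-rich arenes, and the toxicity of the reagent.

The fallback goes through the flavanone and skips 7, 8 and 9. It sets out from 6 and comes back at 10.
- 6 is cyclised by oxa-Michael addition (NaOAc, EtOH, reflux) to racemic 5,7-bis(benzyloxy)-2-[2,4-bis(benzyloxy)phenyl]chroman-4-one F4.
- F4 is treated with PhI(OH)OTs (1.2 equiv) in MeCN at reflux. The enol is attacked by trivalent iodine, the electron-rich ring B aryl migrates from C2 to C3, and proton loss gives isoflavone 10 directly.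

**Further compounds**
F1 | step 11 | 5,2',4'-triacetoxy-7-hydroxy-8-iodoisoflavone | CC(=O)Oc1ccc(-c2coc3c(I)c(O)cc(OC(C)=O)c3c2=O)c(OC(C)=O)c1
F2 | step 11 | 5,7,2',4'-tetraacetoxy-8-iodoisoflavone | CC(=O)Oc1ccc(-c2coc3c(I)c(OC(C)=O)cc(OC(C)=O)c3c2=O)c(OC(C)=O)c1
F3 | step 9 | 5-hydroxy-3-(2,4-dihydroxyphenyl)-7-(3-methylbut-2-enyloxy)-4H-chromen-4-one | CC(C)=CCOc1cc(O)c2c(=O)c(-c3ccc(O)cc3O)coc2c1
F4 | step 5 | racemic 5,7-bis(benzyloxy)-2-[2,4-bis(benzyloxy)phenyl]chroman-4-one | O=C1CC(c2ccc(OCc3ccccc3)cc2OCc2ccccc2)Oc2cc(OCc3ccccc3)cc(OCc3ccccc3)c21
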